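## Retrosynthetic overview

1. Target 13 is a γ-butyrolactone (ring C: O1, C2(=O), C3, C4, C5) with an E-arylidene (ring B, syringyl) on C3 and a benzyl group (ring A, guaiacyl) on the (R)-stereocentre C4. The two phenol MOM ethers are removed last.
2. C3=CH–ring B is disconnected by aldol addition of lactone 7 to MOM-protected syringaldehyde 9, followed by elimination of acetate (steps 6 and 7).
3. The CH2–ring A bond is disconnected by a B-alkyl Suzuki–Miyaura coupling of boronate 4 with aryl bromide 6 (step 4).
4. Ring C is the only ring made; rings A and B are bought. It is closed at C4–C5 by an enantioselective copper-catalysed borylative cyclization of chloromethyl but-3-enoate 2, which in one operation forms the ring, sets C4 and places boron on the exocyclic CH2.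
5. Enabling feature: C4 lies between two CH2 groups, C5 on the ring oxygen O1 and the exocyclic CH2 that leads to ring A. C4 and that CH2 can therefore be the terminal C=C of a but-3-enoate whose ester oxygen O1 already holds C5 as OCH2Cl, and the ester C2=O is placed to chelate copper on C4.

Key step: step 2

Assumption: the sense of induction of the copper catalyst cannot be known in advance; the SEGPHOS antipode used is the one that gives the (R)-boronate, as judged from the first run.

## Route

Step 1
Reactants: 1 but-3-enoic acid
Product: 2 chloromethyl but-3-enoate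
Conditions: ClCH2OSO2Cl, NaHCO3, Bu4NHSO4 (cat.), CH2Cl2/H2O, 0 °C to rt
Reagents that add atoms: chloromethyl chlorosulfate, ClCOS(=O)(=O)Cl
Why: Phase-transfer O-alkylation of the carboxylate (SN2 at the CH2 of the reagent with loss of chlorosulfate) is the standard chloromethyl ester synthesis and is mild enough to leave the β,γ-alkene out of conjugation.

Step 2
Reactants: 2 chloromethyl but-3-enoate
Product: 4 (R)-4-[(4,4,5,5-tetramethyl-1,3,2-dioxaborolan-2-yl)methyl]oxolan-2-one, via β-boryl alkylcopper 3 (not isolated)
Conditions: CuCl (5 mol%), SEGPHOS (6 mol%, the antipode that leads to (R)-4), B2pin2, LiOt-Bu (premixed with B2pin2), THF, 0 °C to rt, slow addition of 2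
Reagents that add atoms: bis(pinacolato)diboron, CC1(C)OB(OC1(C)C)B1OC(C)(C)C(C)(C)O1
Why: Proposed new method: a bisphosphine-ligated borylcopper (monovalent copper, formed from CuCl, LiOt-Bu and B2pin2) should add syn across the terminal alkene of 2 with boron on the terminal carbon and copper on the internal carbon (the future C4), and the secondary alkylcopper 3 should then displace chloride from the OCH2Cl carbon (the future C5); the closest known reaction types are the copper-catalysed borylative exo-cyclization of alkenyl halides bearing an unactivated terminal alkene (racemic, Xantphos) and the enantioselective copper-catalysed borylative cyclopropanation of allylic carbonates and phosphates. Ring C closes in the 5-exo-tet mode. The C4 stereocentre is set in the borylcupration by the chiral bisphosphine, which has to deliver copper to the Re face of the internal alkene carbon, and the C–Cu bond is then replaced by the C–C bond with retention. Regioselectivity (boron terminal, copper internal) rests on the usual preference of ligated Cu–Bpin with simple bisphosphines on 1-alkenes and on five-membered chelation of copper on C4 by the ester carbonyl oxygen. Chemoselectivity for alkene borylcupration over single-electron activation of the C–halogen bond (which would give racemic product through an acyloxymethyl radical) is sought by using the chloride and not the bromide or iodide, and the alkoxide is kept bound as its B2pin2 adduct so that the chloromethyl ester survives. Ring closure must pass through the minor s-cis ester rotamer, which is reachable at room temperature, and no other electrophile competes for the alkylcopper.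

Step 3
Reactants: 5 4-bromo-2-methoxyphenol
Product: 6 4-bromo-2-methoxy-1-(methoxymethoxy)benzene
Conditions: MOMCl, i-Pr2NEt, CH2Cl2, 0 °C to rt
Reagents that add atoms: chloromethyl methyl ether, COCCl
Why: O-alkylation of the phenol gives a MOM ether that is stable to the aqueous base of step 4 and the amide base of step 6.

Step 4
Reactants: 4 (R)-4-[(4,4,5,5-tetramethyl-1,3,2-dioxaborolan-2-yl)methyl]oxolan-2-one; 6 4-bromo-2-methoxy-1-(methoxymethoxy)benzene
Product: 7 (R)-4-{[3-methoxy-4-(methoxymethoxy)phenyl]methyl}oxolan-2-one
Conditions: Pd(OAc)2 (5 mol%), RuPhos (10 mol%), K3PO4, toluene/H2O (10:1), 90 °C; then aq. citric acid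
Reagents that add atoms: none
Why: B-alkyl Suzuki–Miyaura coupling of a primary alkyl pinacol boronate with an aryl bromide under a bulky dialkylbiarylphosphine complex of zerovalent palladium; C4 takes no part, so its configuration is carried through, and the acidic work-up re-closes any lactone opened by the base.

Step 5
Reactants: 8 4-hydroxy-3,5-dimethoxybenzaldehyde (syringaldehyde)
Product: 9 3,5-dimethoxy-4-(methoxymethoxy)benzaldehyde
Conditions: MOMCl, i-Pr2NEt, CH2Cl2, 0 °C to rt
Reagents that add atoms: chloromethyl methyl ether, COCCl
Why: O-alkylation masks the phenol, which would otherwise quench the enolate and deactivate the aldehyde as its phenoxide in step 6.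

Step 6
Reactants: 7 (R)-4-{[3-methoxy-4-(methoxymethoxy)phenyl]methyl}oxolan-2-one; 9 3,5-dimethoxy-4-(methoxymethoxy)benzaldehyde
Product: 10 (3S,4R)-3-{hydroxy[3,5-dimethoxy-4-(methoxymethoxy)phenyl]methyl}-4-{[3-methoxy-4-(methoxymethoxy)phenyl]methyl}oxolan-2-one (both carbinol epimers)
Conditions: LiN(i-Pr)2, THF, −78 °C; then 9; AcOH quench at −78 °C
Reagents that add atoms: none
Why: Lithium enolate aldol addition of a γ-butyrolactone to an aromatic aldehyde; the aldehyde should approach C3 anti to the C4 benzyl group (3,4-trans), and the carbinol configuration does not matter because step 7 erases it.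

Step 7
Reactants: 10 (3S,4R)-3-{hydroxy[3,5-dimethoxy-4-(methoxymethoxy)phenyl]methyl}-4-{[3-methoxy-4-(methoxymethoxy)phenyl]methyl}oxolan-2-one
Product: 12 (3E,4R)-3-{[3,5-dimethoxy-4-(methoxymethoxy)phenyl]methylidene}-4-{[3-methoxy-4-(methoxymethoxy)phenyl]methyl}oxolan-2-one, via acetate 11 (not isolated)
Conditions: Ac2O, Et3N, DMAP (cat.), CH2Cl2, rt; then DBU, toluene, 80 °C
Reagents that add atoms: none
Why: Acetylation followed by DBU-induced E1cB elimination is the standard entry to α-arylidene-γ-butyrolactones and should give the thermodynamically preferred E alkene (aryl anti to the lactone carbonyl); C3 ceases to be a stereocentre and C4 is not touched.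

Step 8
Reactants: 12 (3E,4R)-3-{[3,5-dimethoxy-4-(methoxymethoxy)phenyl]methylidene}-4-{[3-methoxy-4-(methoxymethoxy)phenyl]methyl}oxolan-2-one
Product: 13 (3E,4R)-3-[(4-hydroxy-3,5-dimethoxyphenyl)methylidene]-4-[(4-hydroxy-3-methoxyphenyl)methyl]oxolan-2-one (CNP0351244.1)
Conditions: conc. HCl (cat.), MeOH/THF, 40 °C
Reagents that add atoms: none
Why: Acid-catalysed transacetalization of both aryl MOM ethers to methanol frees the two phenols and traps the formaldehyde unit as dimethoxymethane, without affecting the arylidene lactone or C4.

## Compound list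

1 | but-3-enoic acid | C=CCC(=O)O | starting material
2 | chloromethyl but-3-enoate | C=CCC(=O)OCCl | intermediate
3 | chloromethyl (3R)-3-cuprio-4-(4,4,5,5-tetramethyl-1,3,2-dioxaborolan-2-yl)butanoate (bisphosphine on copper omitted; not isolated) | ClCOC(=O)C[C@H]([Cu])CB1OC(C)(C)C(C)(C)O1 | intermediate
4 | (R)-4-[(4,4,5,5-tetramethyl-1,3,2-dioxaborolan-2-yl)methyl]oxolan-2-one | CC1(C)OB(C[C@H]2COC(=O)C2)OC1(C)C | intermediate
5 | 4-bromo-2-methoxyphenol | COc1cc(Br)ccc1O | starting material
6 | 4-bromo-2-methoxy-1-(methoxymethoxy)benzene | COCOc1ccc(Br)cc1OC | intermediate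
7 | (R)-4-{[3-methoxy-4-(methoxymethoxy)phenyl]methyl}oxolan-2-one | COCOc1ccc(C[C@H]2COC(=O)C2)cc1OC | intermediate
8 | 4-hydroxy-3,5-dimethoxybenzaldehyde | COc1cc(C=O)cc(OC)c1O | starting material
9 | 3,5-dimethoxy-4-(methoxymethoxy)benzaldehyde | COCOc1c(OC)cc(C=O)cc1OC | intermediate
10 | (3S,4R)-3-{hydroxy[3,5-dimethoxy-4-(methoxymethoxy)phenyl]methyl}-4-{[3-methoxy-4-(methoxymethoxy)phenyl]methyl}oxolan-2-one (carbinol epimers) | COCOc1ccc(C[C@H]2COC(=O)[C@@H]2C(O)c2cc(OC)c(OCOC)c(OC)c2)cc1OC | intermediate
11 | acetate of 10 at the carbinol oxygen (not isolated) | COCOc1ccc(C[C@H]2COC(=O)[C@@H]2C(OC(C)=O)c2cc(OC)c(OCOC)c(OC)c2)cc1OC | intermediate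
12 | (3E,4R)-3-{[3,5-dimethoxy-4-(methoxymethoxy)phenyl]methylidene}-4-{[3-methoxy-4-(methoxymethoxy)phenyl]methyl}oxolan-2-one | COCOc1ccc(C[C@H]2COC(=O)/C2=C/c2cc(OC)c(OCOC)c(OC)c2)cc1OC | intermediate
13 | (3E,4R)-3-[(4-hydroxy-3,5-dimethoxyphenyl)methylidene]-4-[(4-hydroxy-3-methoxyphenyl)methyl]oxolan-2-one | COc1cc(C[C@H]2COC(=O)/C2=C/c2cc(OC)c(O)c(OC)c2)ccc1O | target

## Step count and risks

Total step count: 8. Longest linear sequence: 6 steps (steps 1, 2, 4, 6, 7, 8).

Steps most likely to fail:

1. Step 2 (Proposed new method). The alkoxide may attack the chloromethyl ester before borylcupration. Ring closure through the disfavoured s-cis ester rotamer may be slower than protodecupration or β-hydride elimination of the alkylcopper. Single-electron activation of the C–Cl bond may open a radical pathway and erode the enantioselectivity. The fallback sets out from 6 and comes back at 7; it closes ring C at C3–C4 instead and makes steps 1, 2 and 4 unnecessary. A Heck reaction of 6 with allyl alcohol (Pd(OAc)2, Bu4NCl, NaHCO3, DMF, 80 °C) would give 3-[3-methoxy-4-(methoxymethoxy)phenyl]propanal F1. Reduction with NaBH4 in MeOH would give 3-[3-methoxy-4-(methoxymethoxy)phenyl]propan-1-ol F2. Acylation with glyoxylic acid chloride p-toluenesulfonylhydrazone (N,N-dimethylaniline, CH2Cl2, 0 °C; then Et3N) would give 3-[3-methoxy-4-(methoxymethoxy)phenyl]propyl diazoacetate F3. Enantioselective intramolecular carbene C–H insertion into the CH2 β to oxygen with the chiral dirhodium tetrakis(carboxamidate) Rh2(MPPIM)4 (CH2Cl2, reflux; the catalyst antipode that leads to the R series) should then give 7; this is the established entry to (R)-β-benzyl-γ-butyrolactones.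

2. Step 4. Transmetalation of the β-branched primary alkyl boronate may be slow, so that protodeboronation takes over. β-Hydride elimination and reinsertion at the alkylpalladium may move the metal to C4, which would erode the configuration or give an isomeric product. The fallback sets out from 4 and comes back at 7. Oxidation of 4 with NaBO3·4H2O in THF/H2O would give (S)-4-(hydroxymethyl)oxolan-2-one F4. An Appel reaction (CBr4, PPh3, CH2Cl2) would give (R)-4-(bromomethyl)oxolan-2-one F5. Nickel-catalysed reductive cross-electrophile coupling of F5 with 6 (NiI2 hydrate, 4,4′-dimethoxy-2,2′-bipyridine, NaI, pyridine, Zn, DMPU, 60 °C) should give 7. The exocyclic CH2 reacts there as a radical and an alkylnickel, and no organoboron transmetalation is needed.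

3. Step 7. The elimination may give some Z alkene. DBU may also remove the γ-proton at C4 of the product, which would move the double bond into ring C or racemize C4. The fallback sets out from 7 and comes back at 12, bypassing 10 and 11. Treatment of 7 with LiN(i-Pr)2 (2.2 equiv) and ClP(O)(OEt)2 in THF (−78 °C to rt; O-phosphorylation of the enolate, then 1,3 shift of phosphorus from O to C) would give diethyl [(4S)-4-{[3-methoxy-4-(methoxymethoxy)phenyl]methyl}-2-oxooxolan-3-yl]phosphonate F6. The descriptor is 4S only because phosphorus changes the priorities; the spatial arrangement is that of 7. A Horner–Wadsworth–Emmons reaction of F6 with 9 (NaH, THF, 0 °C to rt) should give 12 with E selectivity under non-equilibrating, mildly basic conditions.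

## Further compounds

F1 | step 2 | 3-[3-methoxy-4-(methoxymethoxy)phenyl]propanal | COCOc1ccc(CCC=O)cc1OC
F2 | step 2 | 3-[3-methoxy-4-(methoxymethoxy)phenyl]propan-1-ol | COCOc1ccc(CCCO)cc1OC
F3 | step 2 | 3-[3-methoxy-4-(methoxymethoxy)phenyl]propyl diazoacetate | COCOc1ccc(CCCOC(=O)C=[N+]=[N-])cc1OC
F4 | step 4 | (S)-4-(hydroxymethyl)oxolan-2-one | OC[C@H]1COC(=O)C1
F5 | step 4 | (R)-4-(bromomethyl)oxolan-2-one | BrC[C@H]1COC(=O)C1
F6 | step 7 | diethyl [(4S)-4-{[3-methoxy-4-(methoxymethoxy)phenyl]methyl}-2-oxooxolan-3-yl]phosphonate (C3 epimers) | CCOP(=O)(OCC)C1C(=O)OC[C@@H]1Cc1ccc(OCOC)c(OC)c1
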